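**Plan**

- The four phenols are masked as MOM ethers, and ring B (C1 = carbon bearing CH2O, then C2 Br, C3 O, C4 O, C5 Br, C6 Br) is cut at C1–C2 and C5–C6.
- This works because C2(Br)–C3(O)–C4(O)–C5(Br) of ring B is a mirror-symmetric four-carbon unit, the carbon frame of a 2,5-dibromo-3,4-dialkoxythiophene 1,1-dioxide, and C6(Br)–C1(CH2O) is the two carbons of a 1-bromoalkyne.
- The bromoalkyne is cut at the propargylic C–O bond into propargyl bromide and a ring A benzylic alcohol (C1 CH2O, C2 Br, C3 O, C4 O, C5 H, C6 Br), whose bromines come from phenol-directed dibromination of isovanillin.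
- Forward: the thiophene dioxide (steps 1–4) and the ring A bromoalkyne (steps 5–10) are made separately; ring A is present from the start and ring B is the only ring built, by [4+2] cycloaddition and SO2 loss (step 11), before MOM removal (step 12).
- The target has no stereocentre; only substitution patterns must be controlled, and these are fixed by the symmetry of the diene and by the directing effect of the free phenol in ring A.

Key step: step 11

Remark: all four phenols are carried as MOM ethers because the central p-hydroxybenzylic ether would not survive BBr3 or hydrogenolysis at the end.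

**Route**

Step 1
Reactants: 1 diethyl 3,4-dihydroxythiophene-2,5-dicarboxylate
Product: 2 diethyl 3,4-bis(methoxymethoxy)thiophene-2,5-dicarboxylate
Conditions: MOMCl (2.5 equiv), K2CO3 (3 equiv), DMF, 0 °C → rt
Reagents that add atoms: chloromethyl methyl ether (MOMCl), COCCl
Why: Williamson-type O-alkylation, in which the enolic hydroxyls, acidified by the adjacent ester groups, are deprotonated by K2CO3 and displace chloride from the hard electrophile MOMCl, as in the routine O-alkylations of this dihydroxy diester.

Step 2
Reactants: 2 diethyl 3,4-bis(methoxymethoxy)thiophene-2,5-dicarboxylate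
Product: 3 disodium 3,4-bis(methoxymethoxy)thiophene-2,5-dicarboxylate
Conditions: NaOH (2.05 equiv), EtOH/H2O, 70 °C; evaporation to dryness
Reagents that add atoms: sodium hydroxide, [Na+].[OH-]
Why: Saponification (base-mediated acyl–oxygen ester hydrolysis) cleaves both ethyl esters while the base-stable MOM acetals are untouched, and isolating the dicarboxylate as its sodium salt avoids any acidification.

Step 3
Reactants: 3 disodium 3,4-bis(methoxymethoxy)thiophene-2,5-dicarboxylate
Product: 4 2,5-dibromo-3,4-bis(methoxymethoxy)thiophene
Conditions: NBS (2.1 equiv), H2O/THF, 0 °C → rt, dark; used at once in step 4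
Reagents that add atoms: N-bromosuccinimide, O=C1CCC(=O)N1Br
Why: Decarboxylative bromination (Hunsdiecker-type ipso-bromodecarboxylation), in which electrophilic bromine attacks each carboxylate-bearing α-carbon, activated by sulfur and by the neighbouring alkoxy group, and the σ-complex loses CO2, a transformation established for 3,4-dialkoxythiophene-2,5-dicarboxylic acids.

Step 4
Reactants: 4 2,5-dibromo-3,4-bis(methoxymethoxy)thiophene
Product: 6 2,5-dibromo-3,4-bis(methoxymethoxy)thiophene 1,1-dioxide, via thiophene 1-oxide 5 (not isolated)
Conditions: dimethyldioxirane (3 equiv, ca. 0.08 M in acetone), CH2Cl2, −20 °C → rt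
Reagents that add atoms: dimethyldioxirane, CC1(C)OO1
Why: Oxidation of a thiophene to its 1,1-dioxide by two electrophilic oxygen transfers to sulfur, the second being faster because 1-oxide 5 is no longer aromatic, with a neutral oxidant that spares the acid-labile acetals and with four ring substituents that keep 5 and 6 from Diels–Alder dimerisation.

Step 5
Reactants: 7 isovanillin (3-hydroxy-4-methoxybenzaldehyde)
Product: 9 2,6-dibromo-3-hydroxy-4-methoxybenzaldehyde, via 2-bromoisovanillin 8 (not isolated)
Conditions: Br2 (2.3 equiv), NaOAc, AcOH, rt → 50 °C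
Reagents that add atoms: bromine, BrBr
Why: Electrophilic aromatic bromination directed by the free C3 phenol, which activates only C2 (ortho) and C6 (para), so that the second bromine enters C6 of 8 while C5, meta to the hydroxyl and activated only by the weaker methoxy donor, stays unsubstituted.

Step 6
Reactants: 9 2,6-dibromo-3-hydroxy-4-methoxybenzaldehyde
Product: 10 2,6-dibromo-3,4-dihydroxybenzaldehyde
Conditions: BBr3 (2.5 equiv), CH2Cl2, −78 °C → rt; then H2O, 0 °C
Reagents that add atoms: none
Why: Aryl methyl ether cleavage with BBr3, in which boron binds the ether oxygen, bromide removes the methyl group by SN2 and aqueous work-up hydrolyses the aryl borate to the catechol, the aldehyde being inert at this temperature.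

Step 7
Reactants: 10 2,6-dibromo-3,4-dihydroxybenzaldehyde
Product: 11 2,6-dibromo-3,4-bis(methoxymethoxy)benzaldehyde
Conditions: MOMCl (3 equiv), K2CO3 (4 equiv), acetone, 0 °C → rt, under N2
Reagents that add atoms: chloromethyl methyl ether (MOMCl), COCCl
Why: Williamson-type O-alkylation of both phenoxides with MOMCl installs acetal protecting groups that should survive hydride, NaH and the thermal cycloaddition and still leave under mild acid at the end.

Step 8
Reactants: 11 2,6-dibromo-3,4-bis(methoxymethoxy)benzaldehyde
Product: 12 [2,6-dibromo-3,4-bis(methoxymethoxy)phenyl]methanol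
Conditions: NaBH4, MeOH/THF, 0 °C
Reagents that add atoms: none
Why: Borohydride reduction (1,2-hydride addition) of the aldehyde gives the benzylic alcohol and does not touch aryl bromides or acetals.

Step 9
Reactants: 12 [2,6-dibromo-3,4-bis(methoxymethoxy)phenyl]methanol; 13 propargyl bromide (3-bromoprop-1-yne)
Product: 14 2,6-dibromo-3,4-bis(methoxymethoxy)benzyl prop-2-ynyl ether
Conditions: NaH (1.2 equiv), THF/DMF (4:1), 0 °C; then 13 (1.5 equiv), Bu4NI (cat.), 0 °C → rt
Reagents that add atoms: none
Why: Williamson ether synthesis, in which the benzylic alkoxide displaces bromide from propargyl bromide by SN2 at an unhindered primary carbon, so the two ortho bromines of ring A do not impede the substitution.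

Step 10
Reactants: 14 2,6-dibromo-3,4-bis(methoxymethoxy)benzyl prop-2-ynyl ether
Product: 15 3-bromoprop-2-ynyl 2,6-dibromo-3,4-bis(methoxymethoxy)benzyl ether
Conditions: NBS (1.15 equiv), AgNO3 (10 mol %), acetone, rt, dark
Reagents that add atoms: N-bromosuccinimide, O=C1CCC(=O)N1Br
Why: Silver-catalysed electrophilic bromination of a terminal alkyne, in which the silver acetylide formed reversibly with AgNO3 is brominated by NBS at the sp carbon while the doubly brominated, deactivated arene does not compete.

Step 11
Reactants: 6 2,5-dibromo-3,4-bis(methoxymethoxy)thiophene 1,1-dioxide; 15 3-bromoprop-2-ynyl 2,6-dibromo-3,4-bis(methoxymethoxy)benzyl ether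
Product: 17 2,6-dibromo-3,4-bis(methoxymethoxy)benzyl 2,3,6-tribromo-4,5-bis(methoxymethoxy)benzyl ether, via bridged sulfone adduct 16 (not isolated)
Conditions: 6 (1.5 equiv), PhMe (ca. 1 M in 15), NaHCO3 (solid), BHT (cat.), 110 °C, sealed tube
Reagents that add atoms: none
Why: The cyclic, non-aromatic diene 6 adds suprafacially across the C≡C bond of 15 in a concerted [4+2] cycloaddition that forms the ring B bonds C1–C2 and C5–C6, and the strained 7-thiabicyclo[2.2.1]heptadiene 7,7-dioxide 16 then expels SO2 in a thermally allowed cheletropic step, the gain of benzene aromaticity making the sequence irreversible. The closest known reaction type is the Diels–Alder/SO2-extrusion benzannulation of halogenated thiophene 1,1-dioxides with alkynes, which delivers polyhalobenzenes. Ring B is closed intermolecularly by the [4+2] event, a six-membered ring from a four-carbon and a two-carbon unit, and the extrusion closes no ring but only unbridges the adduct. No stereocentre remains, because the two bridgehead centres of racemic 16 become sp2 carbons of the arene. The step needs chemoselectivity for cross-cycloaddition over self-dimerisation or decomposition of the diene, which the 2,5-bromines and 3,4-alkoxy groups should secure by shielding both diene termini while the sulfone keeps the LUMO low and the alkoxy groups raise the HOMO, and it needs no regiocontrol because the diene has a mirror plane through sulfur, so either alignment of the bromoalkyne gives the same hexasubstituted ring. Solid NaHCO3 traps acid arising from SO2 and adventitious water so that the four acetals survive.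

Step 12
Reactants: 17 2,6-dibromo-3,4-bis(methoxymethoxy)benzyl 2,3,6-tribromo-4,5-bis(methoxymethoxy)benzyl ether
Product: 18 3,4,6-tribromo-5-{[(2,6-dibromo-3,4-dihydroxyphenyl)methoxy]methyl}benzene-1,2-diol (2,6-dibromo-3,4-dihydroxybenzyl 2,3,6-tribromo-4,5-dihydroxybenzyl ether, the target)
Conditions: NaHSO4·SiO2, CH2Cl2, rt; filtration
Reagents that add atoms: none
Why: Acid-catalysed acetal cleavage (MOM ether hydrolysis) on a mildly acidic solid known to be selective for phenolic MOM ethers, where the absence of strong acid and of a nucleophilic solvent should keep the bis-ortho-brominated, inductively deactivated benzylic ether from ionising toward a quinone methide.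

**Compound list**

1 | diethyl 3,4-dihydroxythiophene-2,5-dicarboxylate | CCOC(=O)c1sc(C(=O)OCC)c(O)c1O | starting material
2 | diethyl 3,4-bis(methoxymethoxy)thiophene-2,5-dicarboxylate | CCOC(=O)c1sc(C(=O)OCC)c(OCOC)c1OCOC | intermediate
3 | disodium 3,4-bis(methoxymethoxy)thiophene-2,5-dicarboxylate | COCOc1c(C(=O)[O-])sc(C(=O)[O-])c1OCOC.[Na+].[Na+] | intermediate
4 | 2,5-dibromo-3,4-bis(methoxymethoxy)thiophene | COCOc1c(Br)sc(Br)c1OCOC | intermediate
5 | 2,5-dibromo-3,4-bis(methoxymethoxy)thiophene 1-oxide (not isolated) | COCOC1=C(Br)S(=O)C(Br)=C1OCOC | intermediate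
6 | 2,5-dibromo-3,4-bis(methoxymethoxy)thiophene 1,1-dioxide | COCOC1=C(Br)S(=O)(=O)C(Br)=C1OCOC | intermediate
7 | isovanillin (3-hydroxy-4-methoxybenzaldehyde) | COc1ccc(C=O)cc1O | starting material
8 | 2-bromo-3-hydroxy-4-methoxybenzaldehyde (2-bromoisovanillin, not isolated) | COc1ccc(C=O)c(Br)c1O | intermediate
9 | 2,6-dibromo-3-hydroxy-4-methoxybenzaldehyde | COc1cc(Br)c(C=O)c(Br)c1O | intermediate
10 | 2,6-dibromo-3,4-dihydroxybenzaldehyde | O=Cc1c(Br)cc(O)c(O)c1Br | intermediate
11 | 2,6-dibromo-3,4-bis(methoxymethoxy)benzaldehyde | COCOc1cc(Br)c(C=O)c(Br)c1OCOC | intermediate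
12 | [2,6-dibromo-3,4-bis(methoxymethoxy)phenyl]methanol | COCOc1cc(Br)c(CO)c(Br)c1OCOC | intermediate
13 | propargyl bromide (3-bromoprop-1-yne) | BrCC#C | starting material
14 | 2,6-dibromo-3,4-bis(methoxymethoxy)benzyl prop-2-ynyl ether | C#CCOCc1c(Br)cc(OCOC)c(OCOC)c1Br | intermediate
15 | 3-bromoprop-2-ynyl 2,6-dibromo-3,4-bis(methoxymethoxy)benzyl ether | BrC#CCOCc1c(Br)cc(OCOC)c(OCOC)c1Br | intermediate
16 | 1,4,5-tribromo-6-{[2,6-dibromo-3,4-bis(methoxymethoxy)benzyl]oxymethyl}-2,3-bis(methoxymethoxy)-7-thiabicyclo[2.2.1]hepta-2,5-diene 7,7-dioxide (racemic, not isolated) | COCOC1=C(OCOC)C2(Br)C(Br)=C(COCc3c(Br)cc(OCOC)c(OCOC)c3Br)C1(Br)S2(=O)=O | intermediate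
17 | 2,6-dibromo-3,4-bis(methoxymethoxy)benzyl 2,3,6-tribromo-4,5-bis(methoxymethoxy)benzyl ether | COCOc1cc(Br)c(COCc2c(Br)c(OCOC)c(OCOC)c(Br)c2Br)c(Br)c1OCOC | intermediate
18 | 3,4,6-tribromo-5-{[(2,6-dibromo-3,4-dihydroxyphenyl)methoxy]methyl}benzene-1,2-diol | Oc1cc(Br)c(COCc2c(Br)c(O)c(O)c(Br)c2Br)c(Br)c1O | target

**Count and risks**

Total step count: 12. Longest linear sequence: 8 steps (7 → 18 through steps 5–10, 11 and 12); the thiophene branch contributes 4 steps before the convergent step 11.

Steps most likely to fail:

1. Step 11. The cycloaddition may be slower than thermal decomposition or self-condensation of the push–pull diene, or than oligomerisation of the bromoalkyne, so that little cross-adduct forms. The fallback gives up the cycloaddition, builds ring B by arene bromination and joins the halves by etherification; it sets out from 10 and 12 and comes back at 17. Bromination of 10 at its one free ring position, ortho to the C4 hydroxyl (Br2, AcOH, rt), should give 2,3,6-tribromo-4,5-dihydroxybenzaldehyde F1. MOM protection (MOMCl, K2CO3, acetone) should then give 2,3,6-tribromo-4,5-bis(methoxymethoxy)benzaldehyde F2, and NaBH4 in MeOH/THF should reduce it to [2,3,6-tribromo-4,5-bis(methoxymethoxy)phenyl]methanol F3. An Appel reaction (CBr4, PPh3, CH2Cl2, 0 °C), which generates no acid, should convert F3 into 2,3,6-tribromo-4,5-bis(methoxymethoxy)benzyl bromide F4. Williamson etherification of the sodium alkoxide of 12 (NaH, THF/DMF, Bu4NI cat.) with F4 should deliver 17.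

2. Step 4. Oxygen transfer may go to the electron-rich C=C bonds instead of sulfur, or stall at the 1-oxide, which could then dimerise. The fallback oxidises a silyl-substituted thiophene and installs the bromines afterwards; it sets out from 4 and comes back at 6. Double bromine–lithium exchange on 4 (n-BuLi, 2.2 equiv, THF, −78 °C) and quenching with Me3SiCl should give 3,4-bis(methoxymethoxy)-2,5-bis(trimethylsilyl)thiophene F5. Its sulfur is more nucleophilic and its α-positions are blocked, so mCPBA/NaHCO3 in CH2Cl2 should give 3,4-bis(methoxymethoxy)-2,5-bis(trimethylsilyl)thiophene 1,1-dioxide F6, a class of dioxide that is routinely made this way. Ipso-bromodesilylation of F6 (Br2, AgBF4, CH2Cl2, −30 °C), the reaction by which 2,5-dihalothiophene 1,1-dioxides are obtained from their 2,5-disilyl precursors, should then return 6.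

3. Step 12. Once the para phenols are free, acid may ionise the p-hydroxybenzylic C–O bond toward a quinone methide and cleave the central ether. The fallback removes the acetals by silyl transfer under non-acidic conditions; it sets out from 17 and comes back at 18. Triethylsilyl triflate with 2,2′-bipyridyl in CH2Cl2 (0 °C → rt) should exchange each aromatic MOM group for a silyl group, giving 2,6-dibromo-3,4-bis(triethylsilyloxy)benzyl 2,3,6-tribromo-4,5-bis(triethylsilyloxy)benzyl ether F7. Buffered fluoride (Bu4NF/AcOH, THF, 0 °C) should then cleave the four aryl silyl ethers of F7 to give 18.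

**Further compounds**

F1 | step 11 | 2,3,6-tribromo-4,5-dihydroxybenzaldehyde | O=Cc1c(Br)c(Br)c(O)c(O)c1Br
F2 | step 11 | 2,3,6-tribromo-4,5-bis(methoxymethoxy)benzaldehyde | COCOc1c(Br)c(Br)c(C=O)c(Br)c1OCOC
F3 | step 11 | [2,3,6-tribromo-4,5-bis(methoxymethoxy)phenyl]methanol | COCOc1c(Br)c(Br)c(CO)c(Br)c1OCOC
F4 | step 11 | 2,3,6-tribromo-4,5-bis(methoxymethoxy)benzyl bromide | COCOc1c(Br)c(Br)c(CBr)c(Br)c1OCOC
F5 | step 4 | 3,4-bis(methoxymethoxy)-2,5-bis(trimethylsilyl)thiophene | COCOc1c([Si](C)(C)C)sc([Si](C)(C)C)c1OCOC
F6 | step 4 | 3,4-bis(methoxymethoxy)-2,5-bis(trimethylsilyl)thiophene 1,1-dioxide | COCOC1=C([Si](C)(C)C)S(=O)(=O)C([Si](C)(C)C)=C1OCOC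
F7 | step 12 | 2,6-dibromo-3,4-bis(triethylsilyloxy)benzyl 2,3,6-tribromo-4,5-bis(triethylsilyloxy)benzyl ether | CC[Si](CC)(CC)Oc1cc(Br)c(COCc2c(Br)c(O[Si](CC)(CC)CC)c(O[Si](CC)(CC)CC)c(Br)c2Br)c(Br)c1O[Si](CC)(CC)CC
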